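**Retrosynthetic overview**
- Target ⇒ cross-metathesis on a C8 methacrylate, Nef unmasking of the C1 ketone with transannular hemiketal closure, and catalyst-controlled methyl addition to a C4 ketone ⇒ a ten-membered nitro keto enol lactone.
- Key step: four-carbon ring expansion (intramolecular aldol, then retro-Claisen with a nitronate as leaving carbanion, then enol lactonisation) of a six-membered 2-nitro-2-(3-oxobutyl)cyclohexanone (ring B).
- Ring B ⇐ Michael addition to but-3-en-2-one and Stille hydroxymethylation ⇐ a 2-nitrocyclohexanone closed by carbonylative nitronate acylation of an (E)-2,3-dibromoacrylate, which fixes the C7=C11 geometry.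
- Dibromoacrylate ⇐ anti-bromination and esterification of a γ-hydroxy ynoate ⇐ asymmetric alkynylation (C8) of (R)-3-methyl-4-nitrobutanal ⇐ organocatalytic Michael addition (C10) of nitromethane to crotonaldehyde.
- Ring order: ring B first; then the ten-membered carbocycle and the butenolide in one operation; the oxygen-bridged hemiketal (tetrahydrofuran) last.

Assumption: the target is the single stereoisomer encoded by the given SMILES, (1R,4S,8S,10R) with 5E and a 2E side chain; atoms are numbered as in germacranolides (ring C1–C10, lactone carbons C11–C13, C14 on C10, C15 on C4).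

**Step 1**
Reactants: 1 nitromethane; 2 (E)-but-2-enal
Product: 3 (R)-3-methyl-4-nitrobutanal
Conditions: 1 (3 equiv), (S)-α,α-diphenylprolinol trimethylsilyl ether (10 mol%), PhCO2H (20 mol%), MeOH, rt
Reagents that add atoms: none
Why: Iminium-ion organocatalytic Michael addition (Hayashi–Jørgensen type), in which the diarylprolinol silyl ether blocks one face of the (E)-iminium ion so that the nitronate adds to give the R configuration at the future C10.

**Step 2**
Reactants: 3 (R)-3-methyl-4-nitrobutanal; 4 methyl prop-2-ynoate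
Product: 5 methyl (4S,6R)-4-hydroxy-6-methyl-7-nitrohept-2-ynoate
Conditions: 4 (3 equiv), Me2Zn (3 equiv), ProPhenol ligand (20 mol%; antipode giving Re-face addition), Ph3P=O (40 mol%), PhMe, 4 °C; aq NH4Cl
Reagents that add atoms: none
Why: Catalytic asymmetric alkynylation of an aldehyde by an alkynylzinc on the dinuclear zinc–ProPhenol complex sets C8 (S) under catalyst control, the kinetically slow C–H acidity of the nitroalkane keeping nitroaldol side reactions minor.

**Step 3**
Reactants: 5 methyl (4S,6R)-4-hydroxy-6-methyl-7-nitrohept-2-ynoate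
Product: 6 methyl (2E,4S,6R)-2,3-dibromo-4-hydroxy-6-methyl-7-nitrohept-2-enoate
Conditions: Br2 (1.05 equiv), LiBr (2 equiv), AcOH, 15 °C, dark
Reagents that add atoms: bromine, BrBr
Why: Bromide-assisted electrophilic anti addition of bromine to the ynoate gives the (E)-2,3-dibromoacrylate, so the C3 bromide (future C6 acyl site) is cis to the ester and the geometry of the future C7=C11 alkene is fixed.

**Step 4**
Reactants: 6 methyl (2E,4S,6R)-2,3-dibromo-4-hydroxy-6-methyl-7-nitrohept-2-enoate; 7 methacryloyl chloride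
Product: 8 methyl (2E,4S,6R)-2,3-dibromo-4-(methacryloyloxy)-6-methyl-7-nitrohept-2-enoate
Conditions: 7 (1.5 equiv), pyridine (3 equiv), CH2Cl2, 0 °C
Reagents that add atoms: none
Why: Acylation of the secondary alcohol with an acid chloride and pyridine (too weak a base to form the nitronate) installs the ester that protects O8 and is later elaborated into the side chain.

**Step 5**
Reactants: 8 methyl (2E,4S,6R)-2,3-dibromo-4-(methacryloyloxy)-6-methyl-7-nitrohept-2-enoate
Product: 9 methyl (2E)-2-bromo-2-[(2S,4R)-2-(methacryloyloxy)-4-methyl-5-nitro-6-oxocyclohexylidene]acetate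
Conditions: Pd(OAc)2 (5 mol%), Xantphos (7.5 mol%), CO (1 atm), Cs2CO3 (2.2 equiv), 1,4-dioxane, 70 °C; aq NaH2PO4
Reagents that add atoms: carbon monoxide, [C-]#[O+]
Why: Proposed new method: intramolecular palladium-catalysed carbonylative C-acylation of a nitronate by an alkenyl bromide, reasoning that zerovalent palladium inserts into the more electron-poor β C–Br bond of the 2,3-dibromoacrylate, CO insertion gives an acylpalladium with retained geometry, and the tethered cesium nitronate attacks it at carbon in a six-membered closure (the fully substituted β-carbon resists direct vinylic substitution), forming ring B and the C1–C6 and C6–C7 bonds; the closest known reactions are the intermolecular carbonylative α-arylation of nitromethane with aryl iodides and β-selective cross-couplings of 2,3-dibromoacrylates.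

**Step 6**
Reactants: 9 methyl (2E)-2-bromo-2-[(2S,4R)-2-(methacryloyloxy)-4-methyl-5-nitro-6-oxocyclohexylidene]acetate; 10 but-3-en-2-one
Product: 11 methyl (2E)-2-bromo-2-[(2S,4R)-2-(methacryloyloxy)-4-methyl-5-nitro-6-oxo-5-(3-oxobutyl)cyclohexylidene]acetate
Conditions: 10 (1.5 equiv), Et3N (10 mol%), MeCN, 0 °C
Reagents that add atoms: none
Why: Amine-catalysed Michael addition of the strongly acidic α-nitro ketone C–H to the vinyl ketone, the new quaternary C1 being stereochemically irrelevant because it becomes a nitronate in step 8.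

**Step 7**
Reactants: 11 methyl (2E)-2-bromo-2-[(2S,4R)-2-(methacryloyloxy)-4-methyl-5-nitro-6-oxo-5-(3-oxobutyl)cyclohexylidene]acetate
Product: 13 methyl (2Z)-3-acetoxy-2-[(2S,4R)-2-(methacryloyloxy)-4-methyl-5-nitro-6-oxo-5-(3-oxobutyl)cyclohexylidene]propanoate, via hydroxymethyl compound 12 (not isolated)
Conditions: Bu3SnCH2OH (1.5 equiv), Pd(PPh3)4 (5 mol%), BHT, 1,4-dioxane, 90 °C; then Ac2O, pyridine, 0 °C
Reagents that add atoms: (tributylstannyl)methanol, CCCC[Sn](CCCC)(CCCC)CO; acetic anhydride, CC(=O)OC(C)=O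
Why: Stille (Kosugi–Migita–Stille) hydroxymethylation of the remaining bromide, now a vinylogous acyl bromide, proceeds with retention of alkene geometry and delivers C13, and acetylation in the same flask gives the allylic acetate.

**Step 8**
Reactants: 13 methyl (2Z)-3-acetoxy-2-[(2S,4R)-2-(methacryloyloxy)-4-methyl-5-nitro-6-oxo-5-(3-oxobutyl)cyclohexylidene]propanoate
Product: 16 (5E,8S,10R)-13-acetoxy-8-(methacryloyloxy)-1-nitro-4-oxo-15-norgermacra-5,7(11)-dien-12,6-olide, via bicyclic aldol adduct 14 (not isolated), via ring-opened diketo ester 15 (not isolated)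
Conditions: Bu4NF (1.2 equiv), THF, −20 to 0 °C; then CSA (3 equiv), 4 Å MS, PhMe, 50 °C
Reagents that add atoms: none
Why: Hesse-type ring enlargement of a 2-nitro ketone by four carbons, in which the methyl-ketone enolate adds to C6=O in a six-membered aldol, the alkoxide cleaves the C1–C6 bond (retro-Claisen) with the nitronate as leaving carbanion to give the ten-membered β-diketone, and acid then acylates the C6 enol with the cis ester (enol lactonisation), the ten-membered ring enforcing the ring-cis 5E ylidene geometry.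

**Step 9**
Reactants: 16 (5E,8S,10R)-13-acetoxy-8-(methacryloyloxy)-1-nitro-4-oxo-15-norgermacra-5,7(11)-dien-12,6-olide
Product: 17 (4S,5E,8S,10R)-13-acetoxy-4-hydroxy-8-(methacryloyloxy)-1-nitrogermacra-5,7(11)-dien-12,6-olide
Conditions: Me2Zn (4 equiv), Ti(OiPr)4 (1.2 equiv), bis(hydroxycamphorsulfonamide) ligand of trans-cyclohexane-1,2-diamine (10 mol%; antipode giving Re-face addition), PhMe, rt; aq NH4Cl
Reagents that add atoms: dimethylzinc, C[Zn]C
Why: Ligand-accelerated titanium-catalysed enantioselective 1,2-addition of methylzinc to the enone-type C4 ketone leaves the esters and the nitronate alone, and the chiral bis(sulfonamide) ligand directs methyl to the Re face to set C4 (S).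

**Step 10**
Reactants: 17 (4S,5E,8S,10R)-13-acetoxy-4-hydroxy-8-(methacryloyloxy)-1-nitrogermacra-5,7(11)-dien-12,6-olide
Product: 19 (1R,4S,5E,8S,10R)-13-acetoxy-1-hydroxy-8-(methacryloyloxy)-1,4-epoxygermacra-5,7(11)-dien-12,6-olide, via open hydroxy ketone 18 (not isolated)
Conditions: TiCl3 (aq, 5 equiv), NH4OAc (pH 5–6), THF/H2O, rt
Reagents that add atoms: water, O
Why: Reductive Nef reaction (McMurry conditions), in which trivalent titanium reduces the secondary nitro group to an imine that hydrolyses to the C1 ketone, which the C4 hydroxyl traps transannularly as the five-membered hemiketal, C1 (R) being dictated by C4 through the one-atom oxygen bridge.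

**Step 11**
Reactants: 19 (1R,4S,5E,8S,10R)-13-acetoxy-1-hydroxy-8-(methacryloyloxy)-1,4-epoxygermacra-5,7(11)-dien-12,6-olide; 20 (Z)-but-2-ene-1,4-diol
Product: 21 (1R,4S,5E,8S,10R)-13-acetoxy-1-hydroxy-8-[(2E)-4-hydroxy-2-methylbut-2-enoyloxy]-1,4-epoxygermacra-5,7(11)-dien-12,6-olide
Conditions: 20 (5 equiv), second-generation Hoveyda–Grubbs catalyst RuCl2(H2IMes)(=CH–C6H4-2-OiPr) (10 mol%), CH2Cl2, 40 °C
Reagents that add atoms: none
Why: Olefin cross-metathesis of the 1,1-disubstituted methacrylate with the allylic diol gives the trisubstituted E enoate, while the tri- and tetrasubstituted conjugated ring alkenes do not react.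

**Compound list**
1 | nitromethane | C[N+](=O)[O-] | starting material
2 | (E)-but-2-enal | C/C=C/C=O | starting material
3 | (R)-3-methyl-4-nitrobutanal | [O-][N+](=O)C[C@H](C)CC=O | intermediate
4 | methyl prop-2-ynoate | C#CC(=O)OC | starting material
5 | methyl (4S,6R)-4-hydroxy-6-methyl-7-nitrohept-2-ynoate | [O-][N+](=O)C[C@H](C)C[C@@H](C#CC(=O)OC)O | intermediate
6 | methyl (2E,4S,6R)-2,3-dibromo-4-hydroxy-6-methyl-7-nitrohept-2-enoate | [O-][N+](=O)C[C@H](C)C[C@@H](/C(Br)=C(\Br)C(=O)OC)O | intermediate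
7 | methacryloyl chloride | CC(=C)C(Cl)=O | starting material
8 | methyl (2E,4S,6R)-2,3-dibromo-4-(methacryloyloxy)-6-methyl-7-nitrohept-2-enoate | [O-][N+](=O)C[C@H](C)C[C@@H](/C(Br)=C(\Br)C(=O)OC)OC(=O)C(C)=C | intermediate
9 | methyl (2E)-2-bromo-2-[(2S,4R)-2-(methacryloyloxy)-4-methyl-5-nitro-6-oxocyclohexylidene]acetate (ring B; both C5 epimers) | [O-][N+](=O)C1C(=O)/C(=C(/Br)C(=O)OC)[C@@H](OC(=O)C(C)=C)C[C@H]1C | intermediate
10 | but-3-en-2-one | CC(=O)C=C | starting material
11 | methyl (2E)-2-bromo-2-[(2S,4R)-2-(methacryloyloxy)-4-methyl-5-nitro-6-oxo-5-(3-oxobutyl)cyclohexylidene]acetate (both C5 epimers) | CC(=O)CCC1([N+](=O)[O-])C(=O)/C(=C(/Br)C(=O)OC)[C@@H](OC(=O)C(C)=C)C[C@H]1C | intermediate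
12 | methyl (2Z)-3-hydroxy-2-[(2S,4R)-2-(methacryloyloxy)-4-methyl-5-nitro-6-oxo-5-(3-oxobutyl)cyclohexylidene]propanoate | CC(=O)CCC1([N+](=O)[O-])C(=O)/C(=C(/CO)C(=O)OC)[C@@H](OC(=O)C(C)=C)C[C@H]1C | intermediate
13 | methyl (2Z)-3-acetoxy-2-[(2S,4R)-2-(methacryloyloxy)-4-methyl-5-nitro-6-oxo-5-(3-oxobutyl)cyclohexylidene]propanoate | CC(=O)CCC1([N+](=O)[O-])C(=O)/C(=C(/COC(C)=O)C(=O)OC)[C@@H](OC(=O)C(C)=C)C[C@H]1C | intermediate
14 | bicyclic aldol adduct: methyl (2Z)-3-acetoxy-2-[(2S,4R)-8a-hydroxy-2-(methacryloyloxy)-4-methyl-4a-nitro-7-oxooctahydronaphthalen-1(2H)-ylidene]propanoate | O=C1CCC2([N+](=O)[O-])[C@H](C)C[C@H](OC(=O)C(C)=C)/C(=C(\COC(C)=O)C(=O)OC)C2(O)C1 | intermediate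
15 | ring-opened diketo ester: methyl (2Z)-3-acetoxy-2-[(2S,4R)-2-(methacryloyloxy)-4-methyl-5-nitro-8,10-dioxocyclodecylidene]propanoate | O=C1CCC([N+](=O)[O-])[C@H](C)C[C@H](OC(=O)C(C)=C)/C(=C(\COC(C)=O)C(=O)OC)C(=O)C1 | intermediate
16 | (5E,8S,10R)-13-acetoxy-8-(methacryloyloxy)-1-nitro-4-oxo-15-norgermacra-5,7(11)-dien-12,6-olide (both C1 epimers) | CC(=O)OCC1=C2/C(=C\C(=O)CCC([N+](=O)[O-])[C@H](C)C[C@@H]2OC(=O)C(C)=C)OC1=O | intermediate
17 | (4S,5E,8S,10R)-13-acetoxy-4-hydroxy-8-(methacryloyloxy)-1-nitrogermacra-5,7(11)-dien-12,6-olide (both C1 epimers) | CC(=O)OCC1=C2/C(=C\[C@](O)(C)CCC([N+](=O)[O-])[C@H](C)C[C@@H]2OC(=O)C(C)=C)OC1=O | intermediate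
18 | open hydroxy ketone: (4S,5E,8S,10R)-13-acetoxy-4-hydroxy-8-(methacryloyloxy)-1-oxogermacra-5,7(11)-dien-12,6-olide | CC(=O)OCC1=C2/C(=C\[C@](O)(C)CCC(=O)[C@H](C)C[C@@H]2OC(=O)C(C)=C)OC1=O | intermediate
19 | (1R,4S,5E,8S,10R)-13-acetoxy-1-hydroxy-8-(methacryloyloxy)-1,4-epoxygermacra-5,7(11)-dien-12,6-olide | CC(=O)OCC1=C2/C(=C\[C@]3(C)CC[C@@](O)(O3)[C@H](C)C[C@@H]2OC(=O)C(C)=C)OC1=O | intermediate
20 | (Z)-but-2-ene-1,4-diol | OC/C=C\CO | starting material
21 | CNP0154520.2: (1R,4S,5E,8S,10R)-13-acetoxy-1-hydroxy-8-[(2E)-4-hydroxy-2-methylbut-2-enoyloxy]-1,4-epoxygermacra-5,7(11)-dien-12,6-olide | CC(=O)OCC1=C2/C(=C\[C@]3(C)CC[C@@](O)(O3)[C@H](C)C[C@@H]2OC(=O)/C(C)=C/CO)OC1=O | target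

**Step count**
Total steps: 11. Longest linear sequence: 11 (the route is fully linear).

**The three steps most likely to fail**

Step 5 (the proposed carbonylative nitronate acylation). O-acylation of the nitronate, protodebromination or slow oxidative addition at the fully substituted alkenyl bromide could prevail. The fallback uses known chemistry, sets out from 8 and comes back at 9. Palladium-catalysed hydroxycarbonylation of the β-bromide (Pd(OAc)2, Xantphos, CO, H2O, Et3N, 1,4-dioxane) gives (2E)-3-bromo-4-methoxy-2-[(1S,3R)-1-(methacryloyloxy)-3-methyl-4-nitrobutyl]-4-oxobut-2-enoic acid F1. 1,1'-Carbonyldiimidazole in THF converts it into the acyl imidazole F2. KOtBu in THF at 0 °C then closes ring B by the established C-acylation of a nitronate with an acyl imidazole, giving 9.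

Step 8 (the ring expansion). Under fluoride the enolate may instead cause retro-Michael loss of 10 or vinylogous elimination of the C8 ester. The fallback separates bond formation from fragmentation, sets out from 13 and comes back at 14. LiN(iPr)2 and Me3SiCl in THF at −78 °C give the kinetic trimethylsilyl enol ether of the methyl ketone F3. TiCl4 in CH2Cl2 at −78 °C closes the six-membered ring by a Mukaiyama aldol under non-basic conditions to give the aldol adduct 14, now isolated. Its potassium alkoxide (KH, 18-crown-6, THF, 0 °C) fragments to 15, and the acid lactonisation of step 8 gives 16.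

Step 9 (the methyl addition). The macrocycle may override the ligand, or the zinc nitronate may add transannularly to C6 or poison the catalyst. The fallback relies on substrate control and recycling, sets out from 16 and comes back at 19. MeMgBr with CeCl3 in THF at −78 °C gives 17 together with its (4R)-epimer F4. The mixture is taken through step 10 to give 19 and the (1S,4R)-diastereomeric hemiketal F5, which are separated by chromatography. F5 is equilibrated with PPTS in wet MeCN at 40 °C through the tertiary allylic C4 cation, and 19 is recovered from the resulting mixture.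

**Further compounds**
F1 | step 5 | (2E)-3-bromo-4-methoxy-2-[(1S,3R)-1-(methacryloyloxy)-3-methyl-4-nitrobutyl]-4-oxobut-2-enoic acid | [O-][N+](=O)C[C@H](C)C[C@@H](/C(C(=O)O)=C(\Br)C(=O)OC)OC(=O)C(C)=C
F2 | step 5 | methyl (2E)-2-bromo-4-(1H-imidazol-1-yl)-3-[(1S,3R)-1-(methacryloyloxy)-3-methyl-4-nitrobutyl]-4-oxobut-2-enoate | [O-][N+](=O)C[C@H](C)C[C@@H](/C(C(=O)n1ccnc1)=C(\Br)C(=O)OC)OC(=O)C(C)=C
F3 | step 8 | trimethylsilyl enol ether of 13: methyl (2Z)-3-acetoxy-2-[(2S,4R)-2-(methacryloyloxy)-4-methyl-5-nitro-6-oxo-5-(3-(trimethylsilyloxy)but-3-enyl)cyclohexylidene]propanoate | C=C(O[Si](C)(C)C)CCC1([N+](=O)[O-])C(=O)/C(=C(/COC(C)=O)C(=O)OC)[C@@H](OC(=O)C(C)=C)C[C@H]1C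
F4 | step 9 | (4R,5E,8S,10R)-13-acetoxy-4-hydroxy-8-(methacryloyloxy)-1-nitrogermacra-5,7(11)-dien-12,6-olide (C4 epimer of 17) | CC(=O)OCC1=C2/C(=C\[C@@](O)(C)CCC([N+](=O)[O-])[C@H](C)C[C@@H]2OC(=O)C(C)=C)OC1=O
F5 | step 9 | (1S,4R,5E,8S,10R)-13-acetoxy-1-hydroxy-8-(methacryloyloxy)-1,4-epoxygermacra-5,7(11)-dien-12,6-olide (C1,C4-bis-epimer of 19) | CC(=O)OCC1=C2/C(=C\[C@@]3(C)CC[C@](O)(O3)[C@H](C)C[C@@H]2OC(=O)C(C)=C)OC1=O
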